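**Retrosynthetic overview**

1. Rigidin D ⇐ its bis-MOM ether carried as the 2,4-dimethoxypyrimidine (bis-lactim ether): one acid treatment removes both MOM groups and hydrolyses the lactim ethers to the uracil ring.
2. That precursor ⇐ an amino ynone (4-amino-2,6-dimethoxypyrimidine with an aroylethynyl group at C5) + MOM-protected 4-iodoguaiacol: a Pd-catalysed aminopalladation/reductive elimination closes the pyrrole ring (N7–C6) and forms the C5–aryl bond in the same operation.
3. Amino ynone ⇐ 4-amino-5-iodo-2,6-dimethoxypyrimidine + an aryl propargylic alcohol from vanillin (Sonogashira coupling for the C4a–C5 bond, then alcohol to ketone).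
4. Ring order: the pyrimidine ring and both guaiacyl rings are bought; the pyrrole ring is made last, in the key step; the dilactam is unmasked at the end.
5. Enabling feature: in the pyrrole ring, C6 carries both N7 and the aroyl C=O, C5 carries the aryl group, and N7 sits on C7a next to C4a of the pyrimidine ring. A C5≡C6 alkyne on C4a therefore has the N7 amino group in 5-endo reach of C6.

Key step: step 7

Remark: the target is achiral; the carbinol carbon of 3 and 6 is carried as the racemate and is erased in step 5. 4-Amino-2,6-dimethoxypyrimidine and 4-iodo-2-methoxyphenol are taken as purchasable.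

**Route**

Step 1
Reactants: 1 vanillin
Product: 2 3-methoxy-4-(methoxymethoxy)benzaldehyde
Conditions: MOMCl, iPr2NEt, CH2Cl2, 0 °C to rt
Reagents that add atoms: chloromethyl methyl ether, COCCl
Why: O-alkylation of the acidic phenol by the reactive α-chloro ether (MOM protection) should proceed cleanly, the non-enolisable aldehyde being untouched.

Step 2
Reactants: 2 3-methoxy-4-(methoxymethoxy)benzaldehyde
Product: 3 1-[3-methoxy-4-(methoxymethoxy)phenyl]prop-2-yn-1-ol (racemic)
Conditions: HC≡CMgBr, THF, 0 °C to rt; then H2O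
Reagents that add atoms: ethynylmagnesium bromide, C#C[Mg]Br
Why: 1,2-addition of an alkynyl Grignard reagent to a non-enolisable aryl aldehyde, with the MOM acetal stable to the reagent; the carbinol stereocenter forms as the racemate and is removed in step 5.

Step 3
Reactants: 4 4-amino-2,6-dimethoxypyrimidine
Product: 5 4-amino-5-iodo-2,6-dimethoxypyrimidine
Conditions: NIS, MeCN, rt, dark
Reagents that add atoms: N-iodosuccinimide, O=C1CCC(=O)N1I
Why: electrophilic aromatic iodination at C5, the only ring C–H, which is strongly activated by the flanking amino and methoxy donors.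

Step 4
Reactants: 5 4-amino-5-iodo-2,6-dimethoxypyrimidine; 3 1-[3-methoxy-4-(methoxymethoxy)phenyl]prop-2-yn-1-ol
Product: 6 3-(4-amino-2,6-dimethoxypyrimidin-5-yl)-1-[3-methoxy-4-(methoxymethoxy)phenyl]prop-2-yn-1-ol (racemic)
Conditions: PdCl2(PPh3)2 (cat.), CuI (cat.), Et3N, DMF, 50 °C, degassed
Reagents that add atoms: none
Why: Sonogashira coupling of a heteroaryl iodide with a terminal alkyne; the free amino and hydroxyl groups are tolerated, and the mild temperature should prevent both ring closure of the ortho amino group and isomerisation of the propargylic alcohol.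

Step 5
Reactants: 6 3-(4-amino-2,6-dimethoxypyrimidin-5-yl)-1-[3-methoxy-4-(methoxymethoxy)phenyl]prop-2-yn-1-ol
Product: 7 3-(4-amino-2,6-dimethoxypyrimidin-5-yl)-1-[3-methoxy-4-(methoxymethoxy)phenyl]prop-2-yn-1-one
Conditions: MnO2 (activated, excess), CH2Cl2, rt
Reagents that add atoms: none
Why: MnO2 oxidation of a doubly activated (benzylic and propargylic) alcohol; the ynone should be isolable because closure of the amino group onto the alkyne carbon next to the carbonyl is anti-Michael and does not occur without a metal.

Step 6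
Reactants: 8 4-iodo-2-methoxyphenol
Product: 9 4-iodo-2-methoxy-1-(methoxymethoxy)benzene
Conditions: MOMCl, iPr2NEt, CH2Cl2, 0 °C to rt
Reagents that add atoms: chloromethyl methyl ether, COCCl
Why: MOM protection of the phenol as in step 1, masking the phenoxide so that it cannot add to the ynone in step 7.

Step 7
Reactants: 7 3-(4-amino-2,6-dimethoxypyrimidin-5-yl)-1-[3-methoxy-4-(methoxymethoxy)phenyl]prop-2-yn-1-one; 9 4-iodo-2-methoxy-1-(methoxymethoxy)benzene
Product: 12 {2,4-dimethoxy-5-[3-methoxy-4-(methoxymethoxy)phenyl]-7H-pyrrolo[2,3-d]pyrimidin-6-yl}[3-methoxy-4-(methoxymethoxy)phenyl]methanone, via arylpalladium iodide complex 10 (not isolated), via aryl(pyrrolopyrimidinyl)palladium complex 11 (not isolated)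
Conditions: Pd(PPh3)4 (10 mol %), Cs2CO3, 9 (1.3 equiv), anhydrous MeCN, 80 °C, argon
Reagents that add atoms: none
Why: Zerovalent palladium inserts into the C–I bond of 9 to give 10, whose divalent palladium binds the alkyne of 7 and triggers anti attack of the carbonate-deprotonated amino nitrogen on the alkyne carbon bearing the aroyl group, giving 11, which forms the C5–aryl bond by C–C reductive elimination and returns zerovalent palladium. The closest known reaction type is the Cacchi aminopalladation/reductive elimination synthesis of 2-substituted 3-arylindoles and azaindoles from ortho-alkynyl arylamines and aryl halides. The pyrrole ring closes at N7–C6 in the 5-endo-dig mode, the only ring size open to the ortho amino group, so nitrogen must go to C6 and the aryl group to C5. No stereocenter is formed. The step needs aryl transfer to outrun proton-terminated cyclisation and conjugate addition to the ynone: the acyl group polarises the alkyne against uncatalysed attack at C6, so closure waits for the arylpalladium species, and a carbonate base in MeCN without amine, formate or other hydride donor keeps a hydroarylation/condensation path to a pyrido[2,3-d]pyrimidine from turning over.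

Step 8
Reactants: 12 {2,4-dimethoxy-5-[3-methoxy-4-(methoxymethoxy)phenyl]-7H-pyrrolo[2,3-d]pyrimidin-6-yl}[3-methoxy-4-(methoxymethoxy)phenyl]methanone
Product: 14 rigidin D, via bis-phenol bis-lactim ether 13 (not isolated)
Conditions: HCl, MeOH, 40 °C, then evaporate; 3 M aq HCl/1,4-dioxane, 90 °C
Reagents that add atoms: water, O
Why: acid-catalysed transacetalisation to methanol removes both MOM groups as volatile dimethoxymethane before heating (so no formaldehyde is left to alkylate the phenols), then addition–elimination of water at C2 and C4 of the N-protonated pyrimidine hydrolyses both lactim methyl ethers to the dilactam, while the aryl methyl ethers and the diaryl ketone are stable to aqueous HCl.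

**Compound list**

(In the SMILES of 10 and 11 the P–Pd dative bonds are written with formal charges.)

1 | vanillin (4-hydroxy-3-methoxybenzaldehyde) | COc1cc(C=O)ccc1O | starting material
2 | 3-methoxy-4-(methoxymethoxy)benzaldehyde | COCOc1ccc(C=O)cc1OC | intermediate
3 | 1-[3-methoxy-4-(methoxymethoxy)phenyl]prop-2-yn-1-ol (racemic) | COCOc1ccc(C(O)C#C)cc1OC | intermediate
4 | 4-amino-2,6-dimethoxypyrimidine | COc1cc(N)nc(OC)n1 | starting material
5 | 4-amino-5-iodo-2,6-dimethoxypyrimidine | COc1nc(OC)nc(N)c1I | intermediate
6 | 3-(4-amino-2,6-dimethoxypyrimidin-5-yl)-1-[3-methoxy-4-(methoxymethoxy)phenyl]prop-2-yn-1-ol (racemic) | COCOc1ccc(C(O)C#Cc2c(N)nc(OC)nc2OC)cc1OC | intermediate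
7 | 3-(4-amino-2,6-dimethoxypyrimidin-5-yl)-1-[3-methoxy-4-(methoxymethoxy)phenyl]prop-2-yn-1-one | COCOc1ccc(C(=O)C#Cc2c(N)nc(OC)nc2OC)cc1OC | intermediate
8 | 4-iodo-2-methoxyphenol | COc1cc(I)ccc1O | starting material
9 | 4-iodo-2-methoxy-1-(methoxymethoxy)benzene | COCOc1ccc(I)cc1OC | intermediate
10 | iodo[3-methoxy-4-(methoxymethoxy)phenyl]bis(triphenylphosphine)palladium (divalent palladium) | COCOc1ccc([Pd-2](I)([P+](c2ccccc2)(c2ccccc2)c2ccccc2)[P+](c2ccccc2)(c2ccccc2)c2ccccc2)cc1OC | intermediate (not isolated)
11 | {2,4-dimethoxy-6-[3-methoxy-4-(methoxymethoxy)benzoyl]-7H-pyrrolo[2,3-d]pyrimidin-5-yl}[3-methoxy-4-(methoxymethoxy)phenyl]bis(triphenylphosphine)palladium (divalent palladium) | COCOc1ccc(C(=O)c2[nH]c3nc(OC)nc(OC)c3c2[Pd-2]([P+](c2ccccc2)(c2ccccc2)c2ccccc2)([P+](c2ccccc2)(c2ccccc2)c2ccccc2)c2ccc(OCOC)c(OC)c2)cc1OC | intermediate (not isolated)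
12 | {2,4-dimethoxy-5-[3-methoxy-4-(methoxymethoxy)phenyl]-7H-pyrrolo[2,3-d]pyrimidin-6-yl}[3-methoxy-4-(methoxymethoxy)phenyl]methanone | COCOc1ccc(C(=O)c2[nH]c3nc(OC)nc(OC)c3c2-c2ccc(OCOC)c(OC)c2)cc1OC | intermediate
13 | [5-(4-hydroxy-3-methoxyphenyl)-2,4-dimethoxy-7H-pyrrolo[2,3-d]pyrimidin-6-yl](4-hydroxy-3-methoxyphenyl)methanone | COc1cc(C(=O)c2[nH]c3nc(OC)nc(OC)c3c2-c2ccc(O)c(OC)c2)ccc1O | intermediate (not isolated)
14 | rigidin D, 6-(4-hydroxy-3-methoxybenzoyl)-5-(4-hydroxy-3-methoxyphenyl)-1H-pyrrolo[2,3-d]pyrimidine-2,4(3H,7H)-dione | COc1cc(C(=O)c2[nH]c3[nH]c(=O)[nH]c(=O)c3c2-c2ccc(O)c(OC)c2)ccc1O | target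

**Step count and risks**

Total steps: 8. Longest linear sequence: 6 steps (steps 1, 2, 4, 5, 7, 8, from vanillin).

Steps most likely to fail:

1. Step 7. The ring may close with proton termination before the aryl group is transferred, or the catalyst may stall after carbopalladation followed by condensation of the amino group onto the ketone. The fallback sets out from 7 and 9 and separates ring closure from arylation. Compound 7 would be cyclised by silver-catalysed anti-Michael hydroamination (AgOTf cat., MeCN, 80 °C) to [2,4-dimethoxy-7H-pyrrolo[2,3-d]pyrimidin-6-yl][3-methoxy-4-(methoxymethoxy)phenyl]methanone F1. Iodination at C5 (NIS, DMF, rt) would give the 5-iodo compound F2. In parallel, 9 would be converted by Miyaura borylation (B2pin2, Pd(dppf)Cl2, KOAc, dioxane, 90 °C) into 2-[3-methoxy-4-(methoxymethoxy)phenyl]-4,4,5,5-tetramethyl-1,3,2-dioxaborolane F3. Suzuki–Miyaura coupling of F2 with F3 (Pd(dppf)Cl2, K2CO3, dioxane/H2O, 90 °C) would form the same C5–aryl bond and return to the route at 12.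

2. Step 4. Oxidative addition into the electron-rich, ortho-amino C–I bond may be slow, so that oxidative homocoupling of alkyne 3 or base-induced isomerisation of the aryl propargylic alcohol to an enone takes over. The fallback sets out from 5 and 9 and builds the ynone by carbonylation instead of by oxidation. Sonogashira coupling of 5 with trimethylsilylacetylene (PdCl2(PPh3)2, CuI, Et3N, DMF) would give 4-amino-2,6-dimethoxy-5-[(trimethylsilyl)ethynyl]pyrimidine F4. Desilylation (K2CO3, MeOH) would give 4-amino-5-ethynyl-2,6-dimethoxypyrimidine F5. Carbonylative Sonogashira coupling of F5 with 9 under CO (1 atm; PdCl2(PPh3)2, CuI, Et3N, THF, rt) would give the ynone directly and return to the route at 7, bypassing 6 and step 5.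

3. Step 8. Hydrolysis may stall at the less reactive C2 lactim ether, or prolonged heating in strong acid may erode an aryl methyl ether or let residual formaldehyde equivalents alkylate the phenols. The fallback sets out from 12 and cleaves the O–CH3 bonds instead of the ring C–O bonds. MOM removal alone (HCl, MeOH, rt) would give the bis-phenol 13, now isolated. Iodide-mediated O-demethylation of the lactim ethers (NaI, AcOH, 80 °C; SN2 at the methyl groups) would then pass through (4-hydroxy-3-methoxyphenyl)[5-(4-hydroxy-3-methoxyphenyl)-2-methoxy-4-oxo-3,7-dihydro-4H-pyrrolo[2,3-d]pyrimidin-6-yl]methanone F6 and return to the route at 14.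

Further compounds

F1 | step 7 | [2,4-dimethoxy-7H-pyrrolo[2,3-d]pyrimidin-6-yl][3-methoxy-4-(methoxymethoxy)phenyl]methanone | COCOc1ccc(C(=O)c2cc3c(OC)nc(OC)nc3[nH]2)cc1OC
F2 | step 7 | [5-iodo-2,4-dimethoxy-7H-pyrrolo[2,3-d]pyrimidin-6-yl][3-methoxy-4-(methoxymethoxy)phenyl]methanone | COCOc1ccc(C(=O)c2[nH]c3nc(OC)nc(OC)c3c2I)cc1OC
F3 | step 7 | 2-[3-methoxy-4-(methoxymethoxy)phenyl]-4,4,5,5-tetramethyl-1,3,2-dioxaborolane | COCOc1ccc(B2OC(C)(C)C(C)(C)O2)cc1OC
F4 | step 4 | 4-amino-2,6-dimethoxy-5-[(trimethylsilyl)ethynyl]pyrimidine | COc1nc(OC)nc(N)c1C#C[Si](C)(C)C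
F5 | step 4 | 4-amino-5-ethynyl-2,6-dimethoxypyrimidine | COc1nc(OC)nc(N)c1C#C
F6 | step 8 | (4-hydroxy-3-methoxyphenyl)[5-(4-hydroxy-3-methoxyphenyl)-2-methoxy-4-oxo-3,7-dihydro-4H-pyrrolo[2,3-d]pyrimidin-6-yl]methanone | COc1cc(C(=O)c2[nH]c3nc(OC)[nH]c(=O)c3c2-c2ccc(O)c(OC)c2)ccc1O
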